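The data stem from a simulated flask for substances that don't exist.

I decided to reckon this flask by its coupling partner, not by its clock.

all flasks: substrate 0.18 M

| charge | coupling partner | protic impurity | remark | time |
|---|---|---|---|---|
| north | 0.38 M | 9 mM | run made earlier |  |
| flask | 0.189 M | 9.00 mM |  | 4.0 d |

north run (percent of the substrate charged)

| time / h | over-reaction product / % | target / % |
|---|---|---|
| 5.00 | 5.5 | 1.8 |
| 10.0 | 13.7 | 1.6 |
| 15.0 | 22.0 | 0.9 |
| 20.0 | 30.9 | 1.7 |
| 25.0 | 37.0 | 2.0 |
| 30.0 | 43.2 | 4.4 |

(scatter of a reading: 1 percentage point)

- the numbers in the tables scatter with a standard deviation of 1 percentage point
- reactions considered so far: substrate -> intermediate B; substrate + coupling partner <-> intermediate A; coupling partner + target -> over-reaction product; coupling partner + protic impurity -> quenched reagent; coupling partner + intermediate B <-> target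

* share of over-reaction product in over-reaction product plus target at 2.0 h
* share of over-reaction product in over-reaction product plus target at 12 h
* share of over-reaction product in over-reaction product plus target at 4.0 d
* which of over-reaction product and target there is more of at 4.0 d

The steps considered so far are these: substrate turns into intermediate B, which adds partner reversibly to give target; target adds a second partner to give over-reaction product; substrate also binds partner reversibly as intermediate A; protic impurity quenches partner.

For the first instants I took the quench as the fast step and counted it as finished at once. That costs the flask 4.76% of its partner and leaves 0.180 M free, about one equivalent of substrate. Intermediate A holds partner reversibly, so I did not subtract it.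

For the middle I read the north run. Over-reaction product climbed from 5.5% at 5.00 h to 43.2% at 30.0 h, while target read 4.4% at that last point. I therefore treated target in the north run as a passage rather than a store.

For the end I wanted a number for the charges of this flask. Each over-reaction product costs two partners, so I carried the over-reaction ceiling, free partner divided by twice the substrate charge. In the north run it stood at 103%, above the last reading of over-reaction product there. In this flask it is 50.0%, which makes partner the limiting reagent of the double addition. I expected the rest of the substrate to wait as intermediate B.

The ceiling gives an amount, not a share, so the shares are the forecast's own: 30% at 2.0 h, 70% at 12 h, 72% at 4.0 d, with over-reaction product ahead. For the end it said: “That freezes over-reaction product near 40–45 %, with target around 15 %, plus unconverted B or substrate.”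

The flask gave 22.9%, 68.4% and 94.1%, with over-reaction product ahead, 47.0% against 2.94%.

substrate → intermediate B (k = 1.10 × 10⁻⁵ s⁻¹); substrate + coupling partner ⇌ intermediate A (K = 3.30 M⁻¹, k = 0.00130 M⁻¹ s⁻¹); coupling partner + target → over-reaction product (k = 7.40 × 10⁻⁴ M⁻¹ s⁻¹); coupling partner + protic impurity → quenched reagent (k = 0.00710 M⁻¹ s⁻¹); coupling partner + intermediate B ⇌ target (K = 12.0 M⁻¹, k = 0.00130 M⁻¹ s⁻¹) At 4.00 d over-reaction product in this flask stood below the ceiling of 50.0%, and it reached 49.8% at 40.0 d. The half-life of target by its step to over-reaction product, at charged concentrations, is 0.057 d, short against 4.0 d, and at 4.00 d target was made at 0.135 of the rate at which it was used up, each step taken net. In the neighbour charged with 0.11 M of partner the ceiling is 28.1%, and over-reaction product stood at 25.5% at 4.00 d.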